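Every substrate molecule charged stays countable: substrate, first product with its crystals, double, triple and side product together make up the charge, so you are asking what share of it stands as first product and crystals.

substrate 0.21 M; gas 96 mM (held); time 1.0 h

    substrate + partner → first product + by-product (k1 = 0.0035 M⁻¹ s⁻¹)
    partner + first product → double product + by-product (k2 = 0.0021 M⁻¹ s⁻¹)
    partner + double product → triple product + by-product (k3 = 0.010 M⁻¹ s⁻¹)
    gas ⇌ partner, rate k4*(csat - [partner]) (k4 = 6.1 × 10⁻⁴ s⁻¹, csat = 96 mM)
    crystals ⇌ first product, rate k5*(cs5 - [first product]) while solid is left; crystals form when [first product] > cs5 (cs5 = 0.063 M, k5 = 0.0035 s⁻¹)
    substrate + by-product → side product (k6 = 0.0022 M⁻¹ s⁻¹)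

- amount of first product and crystals together at 1.0 h, in percent of the substrate charged
- the change that raises the amount of first product and crystals together at 1.0 h, in percent of the substrate charged most ("none" if none brings more than 2 percentage points) (Saturday's / Friday's / Sunday's / Thursday's / none)
- amount of first product and crystals together at 1.0 h, in percent of the substrate charged, after Friday's

- Saturday's: doubling the solubility in step 5, all else as stated
- Friday's: doubling the transfer coefficient of step 4, all else as stated
- Sunday's: doubling the saturation concentration of gas, all else as stated
- Thursday's: doubling the dissolution coefficient of step 5, all else as stated

- first product is meant together with its crystals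
- solid, in amounts per volume of the solution: crystals
- at the start none of partner is dissolved
- run time (flask): 1.0 h

Follow one dissolved partner molecule. With substrate near its charge, it reacts with substrate at a frequency of 7.35 × 10⁻⁴ s⁻¹, while transfer returns it to the gas at 6.1 × 10⁻⁴ s⁻¹. Its chance of going back is therefore 45.4 %. That chance times the saturation concentration gives the partner level, the quasi-steady c(partner) 0.0435 M, reached with a delay of 0.207 h, one over the sum of the two frequencies.

How much first product does this level make? Substrate falls pseudo-first-order after the delay, so I reckon that 35.3 % of it reacts. A first-product molecule lives on average through half of that time, and 87.8 % survive the partner. My figure is 31.0 %, with the side reaction left out.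

Does the solid matter? Solubility corresponds to 30.0 % of the charge, and my figure stands 0.97 percentage points above it, so I expect little from Saturday's or Thursday's.

Which change then wins? Sunday's takes the level to 0.0871 M, twice the present one, whereas Friday's reaches 0.0599 M. I choose Sunday's, and the same reckoning gives 39.3 % after Friday's.

The forecast, a little lower than mine on both figures, gave 30 % (27 % to 33 %) and 37 % after Friday's (33 % to 41 %). It chose Sunday's, holding that “doubling the saturation concentration gives the higher partner level throughout”.

The flask gives 29.3 % and 35.6 % after Friday's. The best change is Sunday's, which gains 10 points against 6.3 points for Friday's, while Saturday's and Thursday's gain 0 points and 0 points.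

Climbing towards the level with its delay, partner should stand at 0.0167 M at 0.100 h in this flask, where 0.0167 M is read, and at 0.0377 M in the flask left until 25 min, where 0.0383 M is read. At 1.00 h in this flask, partner stands at 0.0473 M and goes to substrate 2.9 times as fast as to first product, with crystals at 0 %.

Its constants are those of an exercise; the rest is arithmetic.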